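**Retrosynthetic overview**

1. Ring A is a hydroquinone mono-aryl ether: C2 (aryl ether carbon) and C5 (hydroxyl carbon) are para, with C3–OMe and C4–Cl on one side and C1 (ester carbon) and C6–H on the other. It is cut at C5–C6 and traced back to a 4-alkenyl-4-aryloxycyclobutenone, whose four ring carbons become C2–C5 and whose alkene carbons become C1 and C6.
2. The cyclobutenone is cut at the tertiary C–O bond to ring B (arylation of the alkoxide with a ring B aryl(2,4,6-trimethoxyphenyl)iodonium salt) and at the bond to the alkenyl group (2-lithioacrolein acetal added to 3-chloro-4-methoxycyclobutenedione, made from squaric acid).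
3. Ring B is bought as an arene (1-fluoro-3-iodo-5-methylbenzene) and dressed by ortho-lithiation/benzyloxycarbonylation and fluoride displacement. Ring A is the only ring formed (step 8).
4. End game: acetal to aldehyde, chlorite oxidation, methyl ester, then removal of both benzyl groups with BCl3.

Key step: step 8

Remark: the target is achiral. Compounds 6, 7, 14 and 15 carry one quaternary stereocentre and are used as racemates; this centre becomes the planar C2 of ring A in step 8.

**Route**

Step 1
Reactants: 1 squaric acid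
Product: 2 3,4-dichlorocyclobut-3-ene-1,2-dione
Conditions: (COCl)2, cat. DMF, CH2Cl2, 40 °C
Reagents that add atoms: oxalyl chloride, ClC(=O)C(Cl)=O
Why: Vilsmeier-type activation turns both vinylogous acid hydroxyls into vinylogous acyl chlorides, the standard preparation of squaric acid dichloride.

Step 2
Reactants: 2 3,4-dichlorocyclobut-3-ene-1,2-dione
Product: 3 3-chloro-4-methoxycyclobut-3-ene-1,2-dione
Conditions: MeOH (1.0 equiv), CH2Cl2, −20 → 0 °C
Reagents that add atoms: methanol, CO
Why: Addition–elimination at one vinylogous acyl chloride carbon; the new methoxy group deactivates the remaining C–Cl by vinylogous ester resonance, so one equivalent of methanol at low temperature should stop at mono-substitution.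

Step 3
Reactants: 3 3-chloro-4-methoxycyclobut-3-ene-1,2-dione; 4 2-bromo-3,3-diethoxyprop-1-ene
Product: 7 racemic 2-chloro-4-(3,3-diethoxyprop-1-en-2-yl)-4-hydroxy-3-methoxycyclobut-2-en-1-one, via (3,3-diethoxyprop-1-en-2-yl)lithium 5 (not isolated), via lithium alkoxide 6 (not isolated)
Conditions: 4, n-BuLi, THF, −78 °C; then added to 3, THF, −78 °C; sat. aq. NH4Cl, −78 °C
Reagents that add atoms: none
Why: Bromine–lithium exchange gives the alkenyllithium, which as a hard nucleophile should undergo 1,2-addition at the carbonyl attached to the methoxy carbon, because the other carbonyl is deactivated as a vinylogous ester (the regiochemistry known for 3-alkyl-4-alkoxycyclobutenediones); the quaternary centre forms as a racemate and needs no control.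

Step 4
Reactants: 8 1-fluoro-3-iodo-5-methylbenzene
Product: 10 benzyl 2-fluoro-6-iodo-4-methylbenzoate, via (2-fluoro-6-iodo-4-methylphenyl)lithium 9 (not isolated)
Conditions: LiN(iPr)2, THF, −78 °C; then cannulated into ClCO2Bn, THF, −78 °C
Reagents that add atoms: benzyl chloroformate, O=C(Cl)OCc1ccccc1
Why: Directed ortho-lithiation removes the most acidic proton, flanked by fluorine and iodine; at −78 °C the aryllithium should neither lose LiF nor undergo halogen migration, and inverse addition to the chloroformate acylates it once.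

Step 5
Reactants: 10 benzyl 2-fluoro-6-iodo-4-methylbenzoate
Product: 11 benzyl 2-(benzyloxy)-6-iodo-4-methylbenzoate
Conditions: BnOH, NaH, DMF, 0 °C → rt
Reagents that add atoms: benzyl alcohol, OCc1ccccc1
Why: Nucleophilic aromatic substitution of the fluoride, activated by the ortho ester and the meta iodine; attack of benzyloxide on the benzyl ester is degenerate, and iodide is not displaced.

Step 6
Reactants: 11 benzyl 2-(benzyloxy)-6-iodo-4-methylbenzoate
Product: 13 [3-(benzyloxy)-2-(benzyloxycarbonyl)-5-methylphenyl](2,4,6-trimethoxyphenyl)iodonium 4-methylbenzenesulfonate, via hydroxy(tosyloxy)iodane 12 (not isolated)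
Conditions: mCPBA, TsOH·H2O, MeCN, 70 °C; then 1,3,5-trimethoxybenzene, rt; Et2O precipitation
Reagents that add atoms: 1,3,5-trimethoxybenzene, COc1cc(OC)cc(OC)c1; 4-methylbenzenesulfonic acid monohydrate, Cc1ccc(cc1)S(=O)(=O)O.O
Why: Oxidation of the aryl iodide to a Koser-type trivalent iodine species, then electrophilic substitution on trimethoxybenzene (one-pot diaryliodonium synthesis); the iodine stays on its ring B carbon, so the salt is regiodefined.

Step 7
Reactants: 7 racemic 2-chloro-4-(3,3-diethoxyprop-1-en-2-yl)-4-hydroxy-3-methoxycyclobut-2-en-1-one; 13 [3-(benzyloxy)-2-(benzyloxycarbonyl)-5-methylphenyl](2,4,6-trimethoxyphenyl)iodonium 4-methylbenzenesulfonate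
Product: 15 racemic benzyl 2-(benzyloxy)-6-{[3-chloro-1-(3,3-diethoxyprop-1-en-2-yl)-2-methoxy-4-oxocyclobut-2-en-1-yl]oxy}-4-methylbenzoate, via sodium alkoxide 14 (not isolated)
Conditions: NaH added last to 7 + 13, PhMe/THF, 0 °C → rt
Reagents that add atoms: none
Why: Metal-free O-arylation of a tertiary alkoxide with a diaryliodonium salt (ligand exchange at trivalent iodine, then ligand coupling); the electron-rich trimethoxyphenyl group acts as the non-transferred ligand, so the ortho-ester ring B aryl should be delivered, and adding the base last consumes the alkoxide as it forms; the quaternary centre is untouched and stays racemic.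

Step 8
Reactants: 15 racemic benzyl 2-(benzyloxy)-6-{[3-chloro-1-(3,3-diethoxyprop-1-en-2-yl)-2-methoxy-4-oxocyclobut-2-en-1-yl]oxy}-4-methylbenzoate
Product: 18 benzyl 2-(benzyloxy)-6-[3-chloro-6-(diethoxymethyl)-4-hydroxy-2-methoxyphenoxy]-4-methylbenzoate, via dienyl ketene 16 (not isolated), via cyclohexadienone 17 (not isolated)
Conditions: PhMe (dilute, degassed), 110 °C
Reagents that add atoms: none
Why: Heating should break the bond between the carbonyl carbon and the quaternary carbon in a conrotatory 4π ring opening to give dienyl ketene 16; a disrotatory 6π electrocyclisation then joins the ketene carbon (future C5) to the alkene CH2 (future C6), closing the six-membered carbocycle ring A as dienone 17, which enolises to phenol 18. The closest known reaction is the Moore ring expansion of 4-alkenyl-4-hydroxy- and 4-alkoxycyclobutenones to hydroquinones and their monoethers; the aryloxy group on the quaternary carbon is the variation not yet tried. No stereocentre is created, and the racemic quaternary carbon becomes the planar C2. The step needs the alkenyl group to turn inward, and this is secured by the preference of the oxygen donor on the quaternary carbon to rotate outward. A ketene with the aryloxy group inward has no hydroxyl to lactonise and should revert to the cyclobutenone, so material funnels to 18. The positions of the aryl ether, methoxy, chlorine and hydroxyl are fixed by the squarate carbons, so no arene substitution has to be selective.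

Step 9
Reactants: 18 benzyl 2-(benzyloxy)-6-[3-chloro-6-(diethoxymethyl)-4-hydroxy-2-methoxyphenoxy]-4-methylbenzoate
Product: 19 benzyl 2-(benzyloxy)-6-(3-chloro-6-formyl-4-hydroxy-2-methoxyphenoxy)-4-methylbenzoate
Conditions: 1 M HCl, THF, rt
Reagents that add atoms: water, O
Why: Acid-catalysed hydrolysis of a benzaldehyde diethyl acetal; benzyl ester, benzyl ether and diaryl ether should be stable to dilute acid at room temperature.

Step 10
Reactants: 19 benzyl 2-(benzyloxy)-6-(3-chloro-6-formyl-4-hydroxy-2-methoxyphenoxy)-4-methylbenzoate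
Product: 20 2-{3-(benzyloxy)-2-[(benzyloxy)carbonyl]-5-methylphenoxy}-4-chloro-5-hydroxy-3-methoxybenzoic acid
Conditions: NaClO2, NaH2PO4, 2-methyl-2-butene, t-BuOH/H2O, 0 °C → rt
Reagents that add atoms: sodium chlorite, [Na+].[O-]Cl=O
Why: Pinnick oxidation of the aryl aldehyde; excess 2-methyl-2-butene traps hypochlorous acid so that the free phenol ring and the electron-rich ring B are not chlorinated.

Step 11
Reactants: 20 2-{3-(benzyloxy)-2-[(benzyloxy)carbonyl]-5-methylphenoxy}-4-chloro-5-hydroxy-3-methoxybenzoic acid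
Product: 21 methyl 2-{3-(benzyloxy)-2-[(benzyloxy)carbonyl]-5-methylphenoxy}-4-chloro-5-hydroxy-3-methoxybenzoate
Conditions: MeI (1.1 equiv), KHCO3, DMF, rt
Reagents that add atoms: iodomethane, CI
Why: SN2 alkylation of the carboxylate; bicarbonate deprotonates the carboxylic acid but hardly the C5 phenol, so the phenol should stay free.

Step 12
Reactants: 21 methyl 2-{3-(benzyloxy)-2-[(benzyloxy)carbonyl]-5-methylphenoxy}-4-chloro-5-hydroxy-3-methoxybenzoate
Product: 22 2-[3-chloro-4-hydroxy-2-methoxy-6-(methoxycarbonyl)phenoxy]-6-hydroxy-4-methylbenzoic acid (CNP0130950.0)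
Conditions: BCl3, pentamethylbenzene, CH2Cl2, −78 → 0 °C; MeOH/H2O quench
Reagents that add atoms: none
Why: Lewis acid debenzylation with a cation scavenger should cleave the aryl benzyl ether and the chelated salicylate benzyl ester while pentamethylbenzene traps the benzyl cations; unlike hydrogenolysis it does not endanger the aryl chloride, and the methyl ester, the ring A methyl ether (not next to a carbonyl) and the diaryl ether should survive.

**Compound list**

1 | squaric acid (3,4-dihydroxycyclobut-3-ene-1,2-dione) | OC1=C(O)C(=O)C1=O | starting material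
2 | 3,4-dichlorocyclobut-3-ene-1,2-dione | ClC1=C(Cl)C(=O)C1=O | intermediate
3 | 3-chloro-4-methoxycyclobut-3-ene-1,2-dione | COC1=C(Cl)C(=O)C1=O | intermediate
4 | 2-bromo-3,3-diethoxyprop-1-ene | CCOC(OCC)C(Br)=C | starting material
5 | (3,3-diethoxyprop-1-en-2-yl)lithium | [Li]C(=C)C(OCC)OCC | intermediate
6 | racemic lithium 3-chloro-1-(3,3-diethoxyprop-1-en-2-yl)-2-methoxy-4-oxocyclobut-2-en-1-olate | [Li]OC1(C(=C)C(OCC)OCC)C(OC)=C(Cl)C1=O | intermediate
7 | racemic 2-chloro-4-(3,3-diethoxyprop-1-en-2-yl)-4-hydroxy-3-methoxycyclobut-2-en-1-one | CCOC(OCC)C(=C)C1(O)C(OC)=C(Cl)C1=O | intermediate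
8 | 1-fluoro-3-iodo-5-methylbenzene | Cc1cc(F)cc(I)c1 | starting material
9 | (2-fluoro-6-iodo-4-methylphenyl)lithium | [Li]c1c(F)cc(C)cc1I | intermediate
10 | benzyl 2-fluoro-6-iodo-4-methylbenzoate | Cc1cc(F)c(C(=O)OCc2ccccc2)c(I)c1 | intermediate
11 | benzyl 2-(benzyloxy)-6-iodo-4-methylbenzoate | Cc1cc(I)c(C(=O)OCc2ccccc2)c(OCc2ccccc2)c1 | intermediate
12 | benzyl 2-(benzyloxy)-6-[hydroxy(tosyloxy)-λ3-iodanyl]-4-methylbenzoate | Cc1ccc(cc1)S(=O)(=O)OI(O)c1cc(C)cc(OCc2ccccc2)c1C(=O)OCc1ccccc1 | intermediate
13 | [3-(benzyloxy)-2-(benzyloxycarbonyl)-5-methylphenyl](2,4,6-trimethoxyphenyl)iodonium 4-methylbenzenesulfonate | COc1cc(OC)c([I+]c2cc(C)cc(OCc3ccccc3)c2C(=O)OCc2ccccc2)c(OC)c1.Cc1ccc(cc1)S(=O)(=O)[O-] | intermediate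
14 | racemic sodium 3-chloro-1-(3,3-diethoxyprop-1-en-2-yl)-2-methoxy-4-oxocyclobut-2-en-1-olate | [Na+].[O-]C1(C(=C)C(OCC)OCC)C(OC)=C(Cl)C1=O | intermediate
15 | racemic benzyl 2-(benzyloxy)-6-{[3-chloro-1-(3,3-diethoxyprop-1-en-2-yl)-2-methoxy-4-oxocyclobut-2-en-1-yl]oxy}-4-methylbenzoate | CCOC(OCC)C(=C)C1(Oc2cc(C)cc(OCc3ccccc3)c2C(=O)OCc2ccccc2)C(OC)=C(Cl)C1=O | intermediate
16 | benzyl 2-(benzyloxy)-6-{[(3Z)-2-chloro-5-(diethoxymethyl)-3-methoxy-1-oxohexa-1,3,5-trien-4-yl]oxy}-4-methylbenzoate (dienyl ketene; aryloxy and methoxy cis across C3=C4) | O=C=C(Cl)/C(OC)=C(/Oc1cc(C)cc(OCc2ccccc2)c1C(=O)OCc1ccccc1)C(=C)C(OCC)OCC | intermediate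
17 | benzyl 2-(benzyloxy)-6-{[5-chloro-2-(diethoxymethyl)-6-methoxy-4-oxocyclohexa-1,5-dien-1-yl]oxy}-4-methylbenzoate | O=C1CC(C(OCC)OCC)=C(Oc2cc(C)cc(OCc3ccccc3)c2C(=O)OCc2ccccc2)C(OC)=C1Cl | intermediate
18 | benzyl 2-(benzyloxy)-6-[3-chloro-6-(diethoxymethyl)-4-hydroxy-2-methoxyphenoxy]-4-methylbenzoate | CCOC(OCC)c1cc(O)c(Cl)c(OC)c1Oc1cc(C)cc(OCc2ccccc2)c1C(=O)OCc1ccccc1 | intermediate
19 | benzyl 2-(benzyloxy)-6-(3-chloro-6-formyl-4-hydroxy-2-methoxyphenoxy)-4-methylbenzoate | O=Cc1cc(O)c(Cl)c(OC)c1Oc1cc(C)cc(OCc2ccccc2)c1C(=O)OCc1ccccc1 | intermediate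
20 | 2-{3-(benzyloxy)-2-[(benzyloxy)carbonyl]-5-methylphenoxy}-4-chloro-5-hydroxy-3-methoxybenzoic acid | OC(=O)c1cc(O)c(Cl)c(OC)c1Oc1cc(C)cc(OCc2ccccc2)c1C(=O)OCc1ccccc1 | intermediate
21 | methyl 2-{3-(benzyloxy)-2-[(benzyloxy)carbonyl]-5-methylphenoxy}-4-chloro-5-hydroxy-3-methoxybenzoate | COC(=O)c1cc(O)c(Cl)c(OC)c1Oc1cc(C)cc(OCc2ccccc2)c1C(=O)OCc1ccccc1 | intermediate
22 | 2-[3-chloro-4-hydroxy-2-methoxy-6-(methoxycarbonyl)phenoxy]-6-hydroxy-4-methylbenzoic acid | COC(=O)c1cc(O)c(Cl)c(OC)c1Oc1cc(C)cc(O)c1C(=O)O | target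

**Step count**

Total: 12 steps. Longest linear sequence: 9 steps (steps 1, 2, 3, 7, 8, 9, 10, 11, 12; the ring B branch, steps 4, 5, 6 then 7 to 12, is equally long).

**Steps most likely to fail**

Step 7 (arylation of the tertiary alkoxide). The hindered alkoxide may deprotonate the salt next to iodine and send it down an aryne pathway. It may also couple so slowly at the crowded trivalent iodine centre that it is lost to self-condensation first. The fallback sets out from 7 and comes back at 15; it makes the C–O bond by nucleophilic aromatic substitution instead of ligand coupling. Purchased 2,6-difluoro-4-methylbenzaldehyde is treated with benzyl alcohol and K2CO3 in DMF to give 2-(benzyloxy)-6-fluoro-4-methylbenzaldehyde F1. The sodium alkoxide of 7 (NaH, DMF, 0 °C) should displace the remaining fluoride, which is activated by the coplanar ortho formyl group, to give racemic 2-(benzyloxy)-6-{[3-chloro-1-(3,3-diethoxyprop-1-en-2-yl)-2-methoxy-4-oxocyclobut-2-en-1-yl]oxy}-4-methylbenzaldehyde F2. Chlorite oxidation (NaClO2, phosphate buffer near pH 5, 2-methyl-2-butene, 0 °C, kept short to spare the acetal) should give the corresponding benzoic acid F3. BnBr and K2CO3 in DMF then return 15.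

Step 8 (ring expansion). At the temperature needed, the aryloxy group, a weaker donor than alkoxy, may not steer the ring opening well enough, or the dienyl ketene may be diverted or decompose before the 6π closure. The fallback sets out from 7, uses iodide 11, and comes back at 19; it runs the ring expansion on the free tertiary alcohol, the classical substrate, and attaches ring B afterwards. Heating 7 in toluene should give 2-chloro-5-(diethoxymethyl)-3-methoxybenzene-1,4-diol F4, handled under inert gas. MOMCl (1 equiv) and iPr2NEt should protect the more acidic, less hindered hydroxyl next to chlorine to give 3-chloro-6-(diethoxymethyl)-2-methoxy-4-(methoxymethoxy)phenol F5. Ullmann coupling of F5 with 11 (CuI, picolinic acid, K3PO4, DMSO, 90 °C) should give benzyl 2-(benzyloxy)-6-[3-chloro-6-(diethoxymethyl)-2-methoxy-4-(methoxymethoxy)phenoxy]-4-methylbenzoate F6. 1 M HCl in THF then removes the methoxymethyl group and the acetal together and returns aldehyde 19.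

Step 3 (alkenyllithium addition). The organolithium may attack the chlorine-bearing carbon and expel chloride, or add to the other carbonyl. The fallback sets out from 4 and comes back at 7; it introduces chlorine only after the C–C bond is made. Purchased dimethyl squarate is reduced with LiAlH(OtBu)3 (THF, −78 °C) to racemic 4-hydroxy-2,3-dimethoxycyclobut-2-en-1-one F7. Catalytic HCl in CH2Cl2 converts F7 into 3-methoxycyclobut-3-ene-1,2-dione F8. Reagent 5, made from 4 as in step 3, should add to the carbonyl next to the methoxy carbon to give racemic 4-(3,3-diethoxyprop-1-en-2-yl)-4-hydroxy-3-methoxycyclobut-2-en-1-one F9. N-chlorosuccinimide (CH2Cl2, 0 °C) should chlorinate the nucleophilic α-carbon of the vinylogous ester and give 7.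

**Further compounds**

F1 | step 7 | 2-(benzyloxy)-6-fluoro-4-methylbenzaldehyde | Cc1cc(F)c(C=O)c(OCc2ccccc2)c1
F2 | step 7 | racemic 2-(benzyloxy)-6-{[3-chloro-1-(3,3-diethoxyprop-1-en-2-yl)-2-methoxy-4-oxocyclobut-2-en-1-yl]oxy}-4-methylbenzaldehyde | CCOC(OCC)C(=C)C1(Oc2cc(C)cc(OCc3ccccc3)c2C=O)C(OC)=C(Cl)C1=O
F3 | step 7 | racemic 2-(benzyloxy)-6-{[3-chloro-1-(3,3-diethoxyprop-1-en-2-yl)-2-methoxy-4-oxocyclobut-2-en-1-yl]oxy}-4-methylbenzoic acid | CCOC(OCC)C(=C)C1(Oc2cc(C)cc(OCc3ccccc3)c2C(=O)O)C(OC)=C(Cl)C1=O
F4 | step 8 | 2-chloro-5-(diethoxymethyl)-3-methoxybenzene-1,4-diol | CCOC(OCC)c1cc(O)c(Cl)c(OC)c1O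
F5 | step 8 | 3-chloro-6-(diethoxymethyl)-2-methoxy-4-(methoxymethoxy)phenol | CCOC(OCC)c1cc(OCOC)c(Cl)c(OC)c1O
F6 | step 8 | benzyl 2-(benzyloxy)-6-[3-chloro-6-(diethoxymethyl)-2-methoxy-4-(methoxymethoxy)phenoxy]-4-methylbenzoate | CCOC(OCC)c1cc(OCOC)c(Cl)c(OC)c1Oc1cc(C)cc(OCc2ccccc2)c1C(=O)OCc1ccccc1
F7 | step 3 | racemic 4-hydroxy-2,3-dimethoxycyclobut-2-en-1-one | COC1=C(OC)C(=O)C1O
F8 | step 3 | 3-methoxycyclobut-3-ene-1,2-dione | COC1=CC(=O)C1=O
F9 | step 3 | racemic 4-(3,3-diethoxyprop-1-en-2-yl)-4-hydroxy-3-methoxycyclobut-2-en-1-one | CCOC(OCC)C(=C)C1(O)C(OC)=CC1=O
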